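**Retrosynthetic overview**
1. Target 9 comes from 8 by cleaving the 3'-O-acetate; no skeletal change.
2. The C8–prenyl bond of 8 comes from the 5-O-prenyl ether 5 by a tandem aromatic Claisen/Cope rearrangement (O5 → C6 → C8, two [3,3] shifts).
3. Ether 5 comes from 3 by Mitsunobu O-prenylation; 3 from 2 by 3'-O-acetylation; 2 from 1 by selective 7-O-methylation.
4. No ring is formed: both arenes, the pyranone and the (2S) centre are bought in (2S)-hesperetin (1). The A ring is only dearomatised and re-aromatised during the rearrangement.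

Assumption: (2S)-hesperetin (CAS 520-33-2, aglycone of citrus hesperidin) is bought as the single (S)-enantiomer and its ee is confirmed by chiral HPLC on receipt.

**Step 1**
Reactants: 1 (2S)-hesperetin
Product: 2 (2S)-persicogenin (7-O-methylhesperetin)
Conditions: TMSCHN2 (2 M in hexanes, 1.1 equiv, slow addition), toluene–MeOH 4:1, 0 °C → rt, no base
Reagents that add atoms: trimethylsilyldiazomethane, C[Si](C)(C)C=[N+]=[N-]
Why: Chemoselective diazoalkane O-methylation, in which only the vinylogous-acid 7-OH (pKa about 7.5) protonates the reagent while the 3'-OH (pKa about 10) and the chelated 5-OH do not, and the base-free medium cannot open the pyranone, so C2 stays (S).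

**Step 2**
Reactants: 2 (2S)-persicogenin
Product: 3 (2S)-3'-O-acetylpersicogenin
Conditions: Ac2O (1.1 equiv), pyridine, CH2Cl2, 0 °C → rt
Reagents that add atoms: acetic anhydride, CC(=O)OC(C)=O
Why: Selective phenol acylation, because the 5-OH is locked in a hydrogen bond to C4=O and is inert to Ac2O/pyridine without DMAP, so only the 3'-OH is capped and C2 is untouched.

**Step 3**
Reactants: 3 (2S)-3'-O-acetylpersicogenin; 4 prenol (3-methylbut-2-en-1-ol)
Product: 5 (2S)-3'-O-acetyl-5-O-prenylpersicogenin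
Conditions: PPh3 (1.5 equiv), DIAD (1.5 equiv), THF, 0 °C → rt
Reagents that add atoms: none
Why: Mitsunobu etherification alkylates the only remaining acidic O–H (chelated 5-OH) by SN2 on the prenol-derived alkoxyphosphonium under near-neutral conditions, avoiding the carbonate bases that open flavanones to chalcones and racemise C2.

**Step 4**
Reactants: 5 (2S)-3'-O-acetyl-5-O-prenylpersicogenin
Product: 8 (2S)-3'-O-acetyl-8-prenylpersicogenin, via Claisen dienone 6 (not isolated), via Cope dienone 7 (not isolated)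
Conditions: Eu(fod)3 (10 mol %), dry CHCl3, 60 °C, sealed tube, Ar
Reagents that add atoms: none
Why: Eu(III)-catalysed tandem aromatic Claisen/Cope (para-Claisen) rearrangement, in which a [3,3] shift carries the prenyl group from O5 to C6 as a 1,1-dimethylallyl group (6), a second [3,3] shift moves it to C8 with allylic inversion back to prenyl (7), and enolisation restores the chelated 5-OH; C2 is remote and unaffected.

**Step 5**
Reactants: 8 (2S)-3'-O-acetyl-8-prenylpersicogenin
Product: 9 (2S)-5-hydroxy-2-(3-hydroxy-4-methoxyphenyl)-7-methoxy-8-(3-methylbut-2-en-1-yl)chroman-4-one (target)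
Conditions: NH4OAc (8 equiv), MeOH–H2O 4:1, rt
Reagents that add atoms: none
Why: Neutral NH4OAc-mediated methanolysis (transesterification) of the aryl acetate frees the 3'-OH at near-neutral pH, so there is neither retro-oxa-Michael epimerisation of C2 nor acid addition to the prenyl alkene.

**Compound list**
1 | (2S)-hesperetin, (2S)-5,7-dihydroxy-2-(3-hydroxy-4-methoxyphenyl)chroman-4-one | COc1ccc([C@@H]2CC(=O)c3c(O)cc(O)cc3O2)cc1O | starting material
2 | (2S)-persicogenin, (2S)-5-hydroxy-2-(3-hydroxy-4-methoxyphenyl)-7-methoxychroman-4-one | COc1ccc([C@@H]2CC(=O)c3c(O)cc(OC)cc3O2)cc1O | intermediate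
3 | (2S)-3'-O-acetylpersicogenin, 5-[(2S)-5-hydroxy-7-methoxy-4-oxochroman-2-yl]-2-methoxyphenyl acetate | COc1ccc([C@@H]2CC(=O)c3c(O)cc(OC)cc3O2)cc1OC(C)=O | intermediate
4 | prenol, 3-methylbut-2-en-1-ol | CC(C)=CCO | starting material
5 | (2S)-3'-O-acetyl-5-O-prenylpersicogenin, 2-methoxy-5-[(2S)-7-methoxy-5-(3-methylbut-2-enyloxy)-4-oxochroman-2-yl]phenyl acetate | COc1ccc([C@@H]2CC(=O)c3c(OCC=C(C)C)cc(OC)cc3O2)cc1OC(C)=O | intermediate
6 | Claisen dienone, (2S)-2-(3-acetoxy-4-methoxyphenyl)-7-methoxy-6-(2-methylbut-3-en-2-yl)-2,3-dihydrochromene-4,5(6H)-dione (C6 undefined, transient) | COc1ccc([C@@H]2CC(=O)C3=C(O2)C=C(OC)C(C(C)(C)C=C)C3=O)cc1OC(C)=O | intermediate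
7 | Cope dienone, (2S)-2-(3-acetoxy-4-methoxyphenyl)-7-methoxy-8-(3-methylbut-2-enyl)-2,3-dihydrochromene-4,5(8H)-dione (C8 undefined, transient) | COc1ccc([C@@H]2CC(=O)C3=C(O2)C(CC=C(C)C)C(OC)=CC3=O)cc1OC(C)=O | intermediate
8 | (2S)-3'-O-acetyl-8-prenylpersicogenin, 5-[(2S)-5-hydroxy-7-methoxy-8-(3-methylbut-2-enyl)-4-oxochroman-2-yl]-2-methoxyphenyl acetate | COc1ccc([C@@H]2CC(=O)c3c(O)cc(OC)c(CC=C(C)C)c3O2)cc1OC(C)=O | intermediate
9 | (2S)-5-hydroxy-2-(3-hydroxy-4-methoxyphenyl)-7-methoxy-8-(3-methylbut-2-en-1-yl)chroman-4-one | COc1ccc([C@@H]2CC(=O)c3c(O)cc(OC)c(CC=C(C)C)c3O2)cc1O | target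

**Step count**
Total steps: 5. Longest linear sequence: 5 (1 → 2 → 3 → 5 → 8 → 9).

**Three steps most likely to fail, with fallbacks**

Step 4 (Claisen/Cope cascade). The dienone 6 can enolise before the Cope shift and stop at the 6-(1,1-dimethylallyl) phenol, or the Lewis acid can ionise the ether of the electron-rich 7-methoxy ring and cause deprenylation. The fallback sets out from 1 and comes back at 9. It moves the cascade into the 7-O-acetyl series, whose electron-poorer A ring resists ionisation, and methylates last. Compound 1 is acetylated at both non-chelated phenols (Ac2O 2.2 equiv, pyridine, 0 °C) to (2S)-7,3'-di-O-acetylhesperetin F1. Mitsunobu coupling with 4 (PPh3, DIAD, THF) gives (2S)-7,3'-di-O-acetyl-5-O-prenylhesperetin F2. Eu(fod)3 in CHCl3 at 60 °C takes it through the diacetate Claisen dienone F3 and the diacetate Cope dienone F4 to (2S)-7,3'-di-O-acetyl-8-prenylhesperetin F5. NH4OAc in aqueous MeOH removes both acetates to give (2S)-8-prenylhesperetin F6. Its 7-OH, again the most acidic, is methylated with TMSCHN2 in toluene–MeOH to give 9.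

Step 3 (Mitsunobu on the chelated 5-OH). The hydrogen-bonded phenol may be too weakly acidic, giving low conversion or hydrazide adducts. The fallback sets out from 3 and comes back at 5. The ether is made by silver-assisted Williamson (Purdie-type) alkylation instead of redox condensation: prenyl bromide (CC(C)=CCBr) and Ag2O in CH2Cl2 at rt in the dark. No soluble base is present, so C2 is not at risk; this fallback makes no new compound (F0).

Step 5 (acetate removal on an epimerisable flavanone). Neutral methanolysis may be sluggish, and any recourse to carbonate or alkoxide risks ring-opening to the chalcone and loss of ee. The fallback sets out from 2 and comes back at 9. It replaces the ester with a silyl ether that is removed by fluoride. TBSCl and imidazole in DMF at 0 °C silylate the 3'-OH to give (2S)-3'-O-TBS-persicogenin F7. Mitsunobu coupling with 4 gives (2S)-5-O-prenyl-3'-O-TBS-persicogenin F8. Eu(fod)3 in CHCl3 at 60 °C rearranges it through the silyl Claisen dienone F9 and the silyl Cope dienone F10 to (2S)-8-prenyl-3'-O-TBS-persicogenin F11. HF·pyridine in THF at 0 °C then gives 9.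

**Further compounds**
F0 | step 3 | none | none
F1 | step 4 | (2S)-7,3'-di-O-acetylhesperetin | COc1ccc([C@@H]2CC(=O)c3c(O)cc(OC(C)=O)cc3O2)cc1OC(C)=O
F2 | step 4 | (2S)-7,3'-di-O-acetyl-5-O-prenylhesperetin | COc1ccc([C@@H]2CC(=O)c3c(OCC=C(C)C)cc(OC(C)=O)cc3O2)cc1OC(C)=O
F3 | step 4 | diacetate Claisen dienone, (2S)-7-acetoxy-2-(3-acetoxy-4-methoxyphenyl)-6-(2-methylbut-3-en-2-yl)-2,3-dihydrochromene-4,5(6H)-dione | COc1ccc([C@@H]2CC(=O)C3=C(O2)C=C(OC(C)=O)C(C(C)(C)C=C)C3=O)cc1OC(C)=O
F4 | step 4 | diacetate Cope dienone, (2S)-7-acetoxy-2-(3-acetoxy-4-methoxyphenyl)-8-(3-methylbut-2-enyl)-2,3-dihydrochromene-4,5(8H)-dione | COc1ccc([C@@H]2CC(=O)C3=C(O2)C(CC=C(C)C)C(OC(C)=O)=CC3=O)cc1OC(C)=O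
F5 | step 4 | (2S)-7,3'-di-O-acetyl-8-prenylhesperetin | COc1ccc([C@@H]2CC(=O)c3c(O)cc(OC(C)=O)c(CC=C(C)C)c3O2)cc1OC(C)=O
F6 | step 4 | (2S)-8-prenylhesperetin | COc1ccc([C@@H]2CC(=O)c3c(O)cc(O)c(CC=C(C)C)c3O2)cc1O
F7 | step 5 | (2S)-3'-O-TBS-persicogenin | COc1ccc([C@@H]2CC(=O)c3c(O)cc(OC)cc3O2)cc1O[Si](C)(C)C(C)(C)C
F8 | step 5 | (2S)-5-O-prenyl-3'-O-TBS-persicogenin | COc1ccc([C@@H]2CC(=O)c3c(OCC=C(C)C)cc(OC)cc3O2)cc1O[Si](C)(C)C(C)(C)C
F9 | step 5 | silyl Claisen dienone, (2S)-2-[3-(tert-butyldimethylsilyloxy)-4-methoxyphenyl]-7-methoxy-6-(2-methylbut-3-en-2-yl)-2,3-dihydrochromene-4,5(6H)-dione | COc1ccc([C@@H]2CC(=O)C3=C(O2)C=C(OC)C(C(C)(C)C=C)C3=O)cc1O[Si](C)(C)C(C)(C)C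
F10 | step 5 | silyl Cope dienone, (2S)-2-[3-(tert-butyldimethylsilyloxy)-4-methoxyphenyl]-7-methoxy-8-(3-methylbut-2-enyl)-2,3-dihydrochromene-4,5(8H)-dione | COc1ccc([C@@H]2CC(=O)C3=C(O2)C(CC=C(C)C)C(OC)=CC3=O)cc1O[Si](C)(C)C(C)(C)C
F11 | step 5 | (2S)-8-prenyl-3'-O-TBS-persicogenin | COc1ccc([C@@H]2CC(=O)c3c(O)cc(OC)c(CC=C(C)C)c3O2)cc1O[Si](C)(C)C(C)(C)C
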